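(The readings were generated by integration with made-up constants.)

Product J stands in the first reading of both earlier runs and L comes up behind it, so I count what has been made by the G that has gone, per D charged: a turnover number.

| setting | maple | larch | Tuesday's | Wednesday's |
|---|---|---|---|---|
| G | 0.17 M | 0.17 M | 0.17 M | 0.17 M |
| Z | 0.34 M | 0.34 M | 0.340 M | 0.340 M |
| D | 0.073 mM | 0.092 mM | 0.15 mM | 0.10 mM |
| remark | run made earlier | run made earlier |  |  |
| time |  |  | 1.0 h | 1.0 h |

| run | time / min | G / % | L / % | X / % | J / % |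
|---|---|---|---|---|---|
| maple | 2.50 | 99.1 | 0 | 0 | 1.1 |
| maple | 4.00 | 98.6 | 0.2 | 0.4 | 1.6 |
| maple | 6.00 | 98.1 | 0 | 0 | 2.8 |
| maple | 10.0 | 96.5 | 0.3 | 0 | 2.8 |
| maple | 20.0 | 94.8 | 1.6 | 0 | 3.2 |
| maple | 30.0 | 92.6 | 2.5 | 0.2 | 3.8 |
| larch | 2.00 | 99.9 | 0 | 0.6 | 1.4 |
| larch | 6.00 | 97.8 | 0.4 | 0 | 2.2 |
| larch | 10.0 | 95.4 | 0.2 | 0.1 | 3.2 |
| larch | 15.0 | 94.1 | 1.6 | 0 | 4.6 |
| larch | 25.0 | 92.4 | 3.1 | 0.7 | 4.9 |
| larch | 30.0 | 91.3 | 3.0 | 0 | 5.3 |

(scatter of a reading: 0.5 percentage points)

1. which of these there is most of at the end, counted by the G in it, Tuesday's (G / L / X / J)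
2. which of these there is most of at the end, counted by the G in it, Wednesday's (G / L / X / J)
3. the largest of these amounts at the end, in percent of the G charged, Tuesday's
4. the largest of these amounts at the end, in percent of the G charged, Wednesday's



By its last reading the maple run has turned over 172 G per D and the larch run 161, with a scatter of 0.5 percentage points on each reading, so I take them as one curve and pool them, which gives 166 at 30.0 min.

The curve starts steep, with 83.5 turnovers in the first 10.0 min. Then it bends: the next 20.0 min, twice as long, add 82.5. If each 10.0 min brings the same fraction of the one before, that fraction reads 0.612, so on this assumption the rate halves every 14.1 min, and my extrapolated curve runs into a level of 215 turnovers. By 1.0 h my curve stands at 204 G per D charged, the hour's turnover number. With Tuesday's D that leaves 82.0% of the G, and the 18.0% gone, however J, L and X share it, is less than what remains, so I say G.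

The forecast also names G for Tuesday's and G for Wednesday's, in its words “G stays largest in both runs”, but its amounts are 75% for Tuesday's, lower than my 82.0%, and 83% for Wednesday's.

Tuesday's flask gives G at 82.1%. Wednesday's flask gives G at 87.5%.

    J ⇌ L (K = 2.01, k = 5.39 × 10⁻⁴ s⁻¹)
    Z → Q (k = 6.78 × 10⁻⁴ s⁻¹)
    Z + X → E (k = 1.74 M⁻¹ s⁻¹)
    G + D ⇌ X (K = 3.00 M⁻¹, k = 7.36 M⁻¹ s⁻¹)
    E → D + J (k = 1.55 s⁻¹)

Tuesday's ends with 6.7% of its own Z charge free, less than the 82% of its G, and its count is 203 turnovers against my 204. Put to Wednesday's 0.10 mM of D, 204 turnovers leave 88.0% of the G, and that flask holds 87.5%.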